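## Structural features

The target 11 is a paraconic acid: an oxolan-2-one (γ-butyrolactone), numbered here as an oxolane with O1, C2 (bearing the 14-oxopentadecyl chain), C3 (CO2H), C4 (CH3) and C5 (ring carbonyl). C2 (S), C3 (R) and C4 (S) are contiguous stereocentres; chain and carboxyl are trans (2,3), carboxyl and methyl are cis (3,4). The chain is an unbranched spacer of thirteen methylene groups ending in a methyl ketone, with no stereocentre. C3–H and C4–H are both α to a carbonyl group and the cis-3,4 arrangement is expected to be the less stable one, so any enolization of the lactone drains towards the all-trans isomer. The remote methyl ketone is enolizable and electrophilic, which rules out unprotected exposure to organometallic reagents, strong bases or Mannich-type methylenation. The real difficulty is therefore the stereotriad, above all the cis-3,4 pair, which must be set without a late enolate step and in the presence of the free ketone. Read as an open chain, 11 is the γ-lactone of a 2-(1-hydroxyalkyl)-3-methylsuccinic acid, and the same oxygen O1 is also β to the carboxyl carbon on C3. The key step exploits this: O1, C2, C3 and the carboxyl carbon form a latent oxetan-2-one, the retron of a ketene–aldehyde [2+2] cycloaddition, while C4 (with its methyl) and C5 are a 2-methylsuccinate residue that can be bought enantiopure.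

## Logic of the disconnections

In one sentence: an alkaloid-catalysed ketene–aldehyde [2+2] cycloaddition of 8 with 4 gives the cis-oxetanone 9, whose ring strain then drives isomerization to the five-membered lactone 11.

11 ⇒ 10 ⇒ 9. The acyl–oxygen bond O1–C5 of 11 is cut (giving 10), and O1 is joined instead to the carboxyl carbon on C3, with the C5 carboxyl carried as a methyl ester (9). The cut is made there because O1 is β to that carboxyl, so the isomeric lactone is a four-membered ring. The gain is that a five-membered ring with three stereocentres becomes a [2+2] retron while all three centres are carried over unchanged. A cis-oxetanone maps onto the trans-2,3 oxolane because the ring switches from one carboxyl to the other. The forward step must open the four-membered ring by acyl–oxygen cleavage only (retention at C2) and must never leave C4–H or C3–H next to an enolizable carbonyl in base.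

9 ⇒ 4 + 8. The bonds cut are C2–C3 and O1–C(carboxyl), both oxolane numbering of 11. This splits the molecule into the whole C16 chain (4) and a C5 succinate unit (8). It sets C2 and C3 together and leaves C4 as a fixed, purchased centre, so the cis-3,4 relation is a matter of choosing enantiomers, not of a late kinetic step. The forward step needs cis selectivity in the four-membered ring, one absolute sense, reaction at the aldehyde and not the ketone of 4, and no epimerization of the ester-bearing centre of 8.

8 ⇒ 7 ⇒ 6 ⇒ 5. The ketene C=C is traced to HCl loss from 7; the C–Cl bond of 7 to the acid 6; and 6 to the diester 5 by differentiating the two ester groups. The demand is regioselective hydrolysis of the unbranched ester of 5.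

4 ⇒ 3 ⇒ 2 ⇒ 1. The aldehyde is traced to the primary alcohol 3, and the methyl–carbonyl bond of 3 is cut to the N-methoxy-N-methyl amide 2. The amide C–N bond is then cut to the macrolactone 1, which supplies the complete methylene spacer with two differentiated ends. The demands are mono-addition of the methyl nucleophile and oxidation of the primary alcohol without touching the ketone.

## Other disconnections considered

Alternative 1: The first that comes to mind. Cut C2–C3 by an aldol and leave the C4 methyl for last. A chiral-auxiliary syn-aldol of a succinate enolate equivalent with 4 and lactonization would give the C4-unsubstituted acid A1. α-Methylenation to A2 and hydrogenation from the face opposite the C3 carboxyl would then set the cis-3,4 pair. The chosen plan is preferred because this route adds auxiliary attachment and removal plus two C4 operations on an epimerizable lactone. The methylenation (carboxylation with MeOMgOCO2Me, then a Mannich step) would also attack the enolizable methyl ketone, forcing a protecting group. C4 would depend on a final facial selectivity, whereas the chosen plan buys it as a fixed centre.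

Alternative 2: Cut C3–C4 by a [3,3]-sigmatropic shift. Ireland–Claisen rearrangement of the (Z)-allylic propanoate A3 through a chair transition state would give the pentenoic acid A4. Desilylation and lactonization, then oxidative degradation of the vinyl group to the C3 carboxyl, would follow. The chosen plan is preferred because A3 needs an enantiopure silyloxy allylic alcohol (several steps) and the ketone must be masked against the amide base. A C=C bond is built only to be cut down by one carbon. The C3 configuration would rest on acyclic 1,2-induction from the silyloxy centre, which is less secure than catalyst control, and the step count roughly doubles.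

Alternative 3: Strain release from a donor–acceptor cyclopropane. In A5 (from a CuOTf/bis(oxazoline) cyclopropanation of a furoate, ozonolysis and chain addition to the aldehyde), base would remove the oxalate. The cyclopropanolate would open by retro-aldol cleavage and the hydroxy ester would lactonize to the aldehyde A6, to be oxidized to the acid. The chosen plan is preferred because this sequence delivers C4 as CH2. Methylation of the lactone enolate would go anti to the C3 substituent and give the trans-3,4 isomer, so the methylenation–hydrogenation detour of alternative 1 returns. The chain would also have to enter as an organometallic reagent with the ketone protected, and C2 would depend on a Felkin-type addition.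

Key step: step 6

Assumption: O-trimethylsilylquinine is taken to attack through the enolate face that gives the (2S,3R)-oxetanone series drawn for 9, by analogy with other ammonium-enolate reactions of quinine derivatives; if the sense were opposite, the pseudo-enantiomeric O-trimethylsilylquinidine would be used with no other change.

## Steps

Step 1
Reactants: 1 oxacyclohexadecan-2-one (ω-pentadecalactone)
Product: 2 15-hydroxy-N-methoxy-N-methylpentadecanamide
Conditions: MeNH(OMe)·HCl (3 equiv), AlMe3 (3 equiv), CH2Cl2, 0 °C to rt; aq. HCl work-up
Reagents that add atoms: N,O-dimethylhydroxylamine hydrochloride, CNOC.Cl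
Why: Weinreb aminolysis of a lactone by the aluminium amide formed in situ; the macrolactone reacts like an open-chain ester and the ring opening releases the terminal hydroxyl.

Step 2
Reactants: 2 15-hydroxy-N-methoxy-N-methylpentadecanamide
Product: 3 16-hydroxyhexadecan-2-one
Conditions: MeMgBr (3 equiv), THF, 0 °C; aq. NH4Cl
Reagents that add atoms: methylmagnesium bromide, C[Mg]Br
Why: Weinreb ketone synthesis; the first equivalent deprotonates the hydroxyl, and the chelated tetrahedral magnesium adduct survives until work-up, so only one methyl group is added.

Step 3
Reactants: 3 16-hydroxyhexadecan-2-one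
Product: 4 15-oxohexadecanal
Conditions: TEMPO (10 mol %), PhI(OAc)2 (1.1 equiv), CH2Cl2, rt
Reagents that add atoms: none
Why: Oxoammonium (TEMPO) oxidation of a primary alcohol; it stops at the aldehyde in anhydrous medium and leaves the ketone untouched; 4 is used promptly.

Step 4
Reactants: 5 dimethyl (2S)-2-methylbutanedioate (dimethyl (S)-methylsuccinate)
Product: 6 (3S)-4-methoxy-3-methyl-4-oxobutanoic acid
Conditions: porcine pancreatic lipase, 0.1 M phosphate buffer (pH 7.0), rt, pH-stat with 1 M NaOH (1.0 equiv); then 1 M HCl to pH 2
Reagents that add atoms: water, O
Why: Enzymatic regioselective ester hydrolysis; the acyl-enzyme should form at the unbranched CH2CO2Me group while the α-branched ester is shielded, and no bond to the stereocentre is touched at neutral pH.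

Step 5
Reactants: 6 (3S)-4-methoxy-3-methyl-4-oxobutanoic acid
Product: 7 methyl (2S)-4-chloro-2-methyl-4-oxobutanoate
Conditions: (COCl)2 (1.2 equiv), DMF (cat.), CH2Cl2, 0 °C to rt; volatiles removed, used crude
Reagents that add atoms: oxalyl chloride, ClC(=O)C(=O)Cl
Why: Acid chloride formation through the Vilsmeier-type chloroiminium species; it is kept at or below rt so that the ester carbonyl does not close onto the acid chloride, and the stereocentre is not involved.

Step 6
Reactants: 7 methyl (2S)-4-chloro-2-methyl-4-oxobutanoate; 4 15-oxohexadecanal
Product: 9 methyl (2S)-2-[(2S,3R)-4-oxo-2-(14-oxopentadecyl)oxetan-3-yl]propanoate, via methyl (2S)-2-methyl-4-oxobut-3-enoate 8 (not isolated)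
Conditions: O-trimethylsilylquinine (15 mol %), LiClO4 (2 equiv), iPr2NEt (2.5 equiv), CH2Cl2/Et2O 2:1, −78 °C, slow addition of 7 (2 equiv) to 4 (1 equiv)
Reagents that add atoms: none
Why: iPr2NEt dehydrochlorinates 7 to ketene 8, which the quinuclidine nitrogen of the alkaloid captures as a Z-configured acylammonium enolate. The lithium cation binds the aldehyde oxygen of 4 and the enolate oxygen, so the bond that becomes C2–C3 of 11 forms through a closed chair-like transition state; the lithium aldolate then closes onto the acylammonium carbonyl by 4-exo-trig acyl substitution, forming the ring O–C(=O) bond and releasing the catalyst. The closest known reaction type is the cinchona alkaloid/lithium salt-catalysed acyl halide–aldehyde cyclocondensation (a net ketene–aldehyde [2+2] cycloaddition), established for alkyl-substituted ketenes and unbranched aliphatic aldehydes. Both new stereocentres are set together: the Z enolate and the equatorial aldehyde chain in the chair give the cis ring, and the alkaloid, which blocks one enolate face with its quinoline and silyl ether, fixes the absolute sense as (2S,3R). The (S) centre already present in 8 is one atom away from the reacting carbon and differs only in CH3 versus CO2CH3, so catalyst control should dominate, and it is not enolized by iPr2NEt at −78 °C. Chemoselectivity for the aldehyde is needed and is secured because the lithium-activated aldehyde is far more electrophilic than the methyl ketone, which is not a partner in this reaction type at −78 °C. Slow addition of 7 keeps the concentration of 8 low and suppresses ketene dimerization.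

Step 7
Reactants: 9 methyl (2S)-2-[(2S,3R)-4-oxo-2-(14-oxopentadecyl)oxetan-3-yl]propanoate
Product: 11 (2S,3R,4S)-4-methyl-5-oxo-2-(14-oxopentadecyl)oxolane-3-carboxylic acid, via (2R,3S)-2-[(1S)-1-hydroxy-15-oxohexadecyl]-3-methylbutanedioic acid 10 (not isolated)
Conditions: LiOH·H2O (4 equiv), THF/H2O 3:1, 0 °C to rt; then 1 M HCl to pH 1, rt
Reagents that add atoms: lithium hydroxide, [Li+].[OH-]
Why: Strain-driven acyl–oxygen opening of the oxetanone by hydroxide and saponification of the methyl ester give the dicarboxylate of 10, in which neither α-centre is enolizable. On acidification the hydroxyl, γ to the C5 carboxyl, closes by 5-exo-trig lactonization and leaves the former oxetanone carbonyl as the free C3 carboxyl. No bond to a stereocentre is broken, so cis-9 gives the trans-2,3, cis-3,4 acid.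

## Compound list

1 | oxacyclohexadecan-2-one (ω-pentadecalactone) | O=C1CCCCCCCCCCCCCCO1 | starting material
2 | 15-hydroxy-N-methoxy-N-methylpentadecanamide | CON(C)C(=O)CCCCCCCCCCCCCCO | intermediate
3 | 16-hydroxyhexadecan-2-one | CC(=O)CCCCCCCCCCCCCCO | intermediate
4 | 15-oxohexadecanal | CC(=O)CCCCCCCCCCCCCC=O | intermediate
5 | dimethyl (2S)-2-methylbutanedioate | COC(=O)[C@@H](C)CC(=O)OC | starting material
6 | (3S)-4-methoxy-3-methyl-4-oxobutanoic acid | COC(=O)[C@@H](C)CC(=O)O | intermediate
7 | methyl (2S)-4-chloro-2-methyl-4-oxobutanoate | COC(=O)[C@@H](C)CC(=O)Cl | intermediate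
8 | methyl (2S)-2-methyl-4-oxobut-3-enoate (ketene, not isolated) | COC(=O)[C@@H](C)C=C=O | intermediate
9 | methyl (2S)-2-[(2S,3R)-4-oxo-2-(14-oxopentadecyl)oxetan-3-yl]propanoate | CC(=O)CCCCCCCCCCCCC[C@@H]1OC(=O)[C@@H]1[C@H](C)C(=O)OC | intermediate
10 | (2R,3S)-2-[(1S)-1-hydroxy-15-oxohexadecyl]-3-methylbutanedioic acid (not isolated) | CC(=O)CCCCCCCCCCCCC[C@H](O)[C@H](C(=O)O)[C@H](C)C(=O)O | intermediate
11 | (2S,3R,4S)-4-methyl-5-oxo-2-(14-oxopentadecyl)oxolane-3-carboxylic acid | CC(=O)CCCCCCCCCCCCC[C@@H]1OC(=O)[C@@H](C)[C@H]1C(=O)O | target

## Step count and least certain steps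

Total step count: 7. Longest linear sequence: 5 (steps 1, 2, 3, 6, 7); the second branch (steps 4, 5) joins at step 6.

Step 6 (key step). The β-branched ketene 8 may be captured by the aldehyde too slowly, so that ketene dimerization takes over. The existing (S) centre may be mismatched with the alkaloid, which would erode the cis preference or the facial selectivity. The fallback replaces the catalytic cycloaddition by an auxiliary-controlled boron aldol; it sets out from 7 and returns at 10. Acid chloride 7 acylates the lithium salt of (4R)-4-benzyl-1,3-oxazolidin-2-one (n-BuLi, THF, −78 °C) to give the imide methyl (2S)-4-[(4R)-4-benzyl-2-oxo-1,3-oxazolidin-3-yl]-2-methyl-4-oxobutanoate F1. Enolization of the imide methylene with Bu2BOTf/iPr2NEt and addition of 4 (CH2Cl2, −78 to 0 °C) should give, through the Z boron enolate and a chair transition state, the syn-aldol methyl (2S)-2-[(2R,3S)-1-[(4R)-4-benzyl-2-oxo-1,3-oxazolidin-3-yl]-3-hydroxy-1,17-dioxooctadecan-2-yl]propanoate F2. LiOH/H2O2 in THF/H2O then removes the auxiliary and the methyl ester to give 10, which closes to 11 on acidification as in step 7.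

Step 7. Slow saponification of the α-branched methyl ester may allow enolization at the methyl-bearing centre in a transient lactone or ester. The neighbouring carboxylate may also open the four-membered ring at the alkyl carbon, inverting C2. The fallback avoids base altogether; it sets out from 9 and returns at 11. Acid-catalysed methanolysis of the oxetanone (camphorsulfonic acid, MeOH, rt, no dehydrating agent) gives a β-hydroxy ester that relactonizes onto the neighbouring ester to give methyl (2S,3R,4S)-4-methyl-5-oxo-2-(14-oxopentadecyl)oxolane-3-carboxylate F3. Its ester is then hydrolysed under acid (6 M HCl/1,4-dioxane, 60 °C), where enolization of the lactone is slow, to give 11.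

Step 4. The lipase may hydrolyse the branched ester as well, or accept this enantiomer only slowly, giving the regioisomeric half-ester or poor conversion. The fallback differentiates the carboxyls through the cyclic anhydride and orthogonal esters; it sets out from 5 and returns at 6. Full hydrolysis of 5 (aq. HCl, reflux) gives (2S)-2-methylbutanedioic acid F4, and acetyl chloride at reflux closes it to (3S)-3-methyloxolane-2,5-dione F5. Benzyl alcohol with catalytic DMAP opens F5 at the less hindered carbonyl to give (2S)-4-(benzyloxy)-2-methyl-4-oxobutanoic acid F6, purified by crystallization. MeI/K2CO3 in DMF gives 4-benzyl 1-methyl (2S)-2-methylbutanedioate F7, and hydrogenolysis (H2, palladium on carbon, EtOAc) returns 6.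

## Further compounds

F1 | step 6 | methyl (2S)-4-[(4R)-4-benzyl-2-oxo-1,3-oxazolidin-3-yl]-2-methyl-4-oxobutanoate | COC(=O)[C@@H](C)CC(=O)N1[C@H](Cc2ccccc2)COC1=O
F2 | step 6 | methyl (2S)-2-[(2R,3S)-1-[(4R)-4-benzyl-2-oxo-1,3-oxazolidin-3-yl]-3-hydroxy-1,17-dioxooctadecan-2-yl]propanoate | CC(=O)CCCCCCCCCCCCC[C@H](O)[C@H](C(=O)N1[C@H](Cc2ccccc2)COC1=O)[C@H](C)C(=O)OC
F3 | step 7 | methyl (2S,3R,4S)-4-methyl-5-oxo-2-(14-oxopentadecyl)oxolane-3-carboxylate | CC(=O)CCCCCCCCCCCCC[C@@H]1OC(=O)[C@@H](C)[C@H]1C(=O)OC
F4 | step 4 | (2S)-2-methylbutanedioic acid | OC(=O)[C@@H](C)CC(=O)O
F5 | step 4 | (3S)-3-methyloxolane-2,5-dione | C[C@H]1CC(=O)OC1=O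
F6 | step 4 | (2S)-4-(benzyloxy)-2-methyl-4-oxobutanoic acid | OC(=O)[C@@H](C)CC(=O)OCc1ccccc1
F7 | step 4 | 4-benzyl 1-methyl (2S)-2-methylbutanedioate | COC(=O)[C@@H](C)CC(=O)OCc1ccccc1
A1 | alternative 1 | (2S,3R)-5-oxo-2-(14-oxopentadecyl)oxolane-3-carboxylic acid | CC(=O)CCCCCCCCCCCCC[C@@H]1OC(=O)C[C@H]1C(=O)O
A2 | alternative 1 | (2S,3R)-4-methylidene-5-oxo-2-(14-oxopentadecyl)oxolane-3-carboxylic acid | CC(=O)CCCCCCCCCCCCC[C@@H]1OC(=O)C(=C)[C@H]1C(=O)O
A3 | alternative 2 | (2Z,4S)-4-[(tert-butyldimethylsilyl)oxy]-17-(2-methyl-1,3-dioxolan-2-yl)heptadec-2-en-1-yl propanoate | CCC(=O)OC/C=C\[C@@H](O[Si](C)(C)C(C)(C)C)CCCCCCCCCCCCCC1(C)OCCO1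
A4 | alternative 2 | (2S,3R)-3-[(1S)-1-[(tert-butyldimethylsilyl)oxy]-14-(2-methyl-1,3-dioxolan-2-yl)tetradecyl]-2-methylpent-4-enoic acid | CC1(OCCO1)CCCCCCCCCCCCC[C@H](O[Si](C)(C)C(C)(C)C)[C@H](C=C)[C@H](C)C(=O)O
A5 | alternative 3 | ethyl (1S,2S,3R)-3-[(1S)-1-hydroxy-14-(2-methyl-1,3-dioxolan-2-yl)tetradecyl]-2-{[methoxy(oxo)acetyl]oxy}cyclopropane-1-carboxylate | CCOC(=O)[C@@H]1[C@@H](OC(=O)C(=O)OC)[C@H]1[C@@H](O)CCCCCCCCCCCCCC2(C)OCCO2
A6 | alternative 3 | (2S,3R)-2-[13-(2-methyl-1,3-dioxolan-2-yl)tridecyl]-5-oxooxolane-3-carbaldehyde | CC1(CCCCCCCCCCCCC[C@@H]2OC(=O)C[C@H]2C=O)OCCO1
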